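With germacrane numbering, the two oxepanes are read as one ten-membered carbocycle (C1–C10) pinned by the C5–O–C10 ether and carrying a trans C7–C8 α-methylene-γ-lactone. The carbocycle is cut at C7–C8. Because O5 sits 1,3 to C7, C12 can be parked on O5 as a 3-(bromomethyl)dihydropyranone, tethered through C4–C1 to a 9,10-epoxy aldehyde (C8) built from geraniol. One CrCl2-mediated allylation then forms C7–C8, closes the ten-membered ring, sets C7 and C8, reveals the C11=C13 methylene and, by acyl shift from O5 to O8, the γ-lactone. The freed C5 hydroxyl finally opens the epoxide at C10, closing both oxepanes.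

Key step: step 11

Remark: germacrane atom numbers (ring C1–C10; lactone C11–C13; C14 on C10; C15 on C4) are used for every intermediate. The ligand and pinene antipodes in steps 3, 5 and 13 are assigned from the established facial preferences of these reagents.

Step 1
Reactants: 1 geraniol
Product: 2 geranyl tert-butyldimethylsilyl ether
Conditions: TBSCl, imidazole, DMF, 0 °C to rt
Reagents that add atoms: tert-butyldimethylsilyl chloride, CC(C)(C)[Si](C)(C)Cl
Why: Standard silylation of a primary allylic alcohol (imidazole-mediated silyl transfer); no stereocentre is involved.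

Step 2
Reactants: 2 geranyl tert-butyldimethylsilyl ether
Product: 4 (2E,6E)-8-[(tert-butyldimethylsilyl)oxy]-2,6-dimethylocta-2,6-dien-1-ol, via enal 3 (not isolated)
Conditions: SeO2 (0.3 equiv), t-BuOOH (3 equiv), salicylic acid (0.1 equiv), CH2Cl2, rt; then NaBH4, MeOH, 0 °C
Reagents that add atoms: tert-butyl hydroperoxide, CC(C)(C)OO; selenium dioxide (catalytic oxygen carrier), O=[Se]=O
Why: SeO2 allylic oxidation (ene reaction, then [2,3]-sigmatropic shift) should attack the E-methyl group of the more electron-rich terminal alkene with retention of E geometry, and NaBH4 returns the over-oxidised fraction, enal 3, to 4 by 1,2-reduction.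

Step 3
Reactants: 4 (2E,6E)-8-[(tert-butyldimethylsilyl)oxy]-2,6-dimethylocta-2,6-dien-1-ol
Product: 5 (2S,6E)-8-[(tert-butyldimethylsilyl)oxy]-2,6-dimethyloct-6-en-1-ol
Conditions: Ru(OAc)2[(S)-BINAP] (1 mol%), H2 (100 atm), MeOH, rt
Reagents that add atoms: none
Why: Noyori asymmetric hydrogenation of an allylic alcohol: only the alkene next to the free carbinol can chelate ruthenium, so the silylated 9,10-alkene should stay, and the S ligand is chosen by carrying over the face selection known for geraniol, which gives 4S here (a minor 4R component would leave as a diastereomer after step 5).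

Step 4
Reactants: 5 (2S,6E)-8-[(tert-butyldimethylsilyl)oxy]-2,6-dimethyloct-6-en-1-ol
Product: 6 (2S,6E)-8-[(tert-butyldimethylsilyl)oxy]-2,6-dimethyloct-6-enal
Conditions: TEMPO (0.1 equiv), PhI(OAc)2 (1.1 equiv), CH2Cl2, rt; used crude at once
Reagents that add atoms: none
Why: Oxoammonium (TEMPO) oxidation of a primary alcohol stops at the aldehyde under neutral, non-enolising conditions, so the C4 centre next to the new formyl group should keep its configuration.

Step 5
Reactants: 6 (2S,6E)-8-[(tert-butyldimethylsilyl)oxy]-2,6-dimethyloct-6-enal + 7 allylmagnesium bromide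
Product: 9 (4R,5S,9E)-11-[(tert-butyldimethylsilyl)oxy]-5,9-dimethylundeca-1,9-dien-4-ol, via allylborane 8 (not isolated)
Conditions: (+)-Ipc2BOMe (from (−)-α-pinene), 7, Et2O, 0 °C to rt; then 6, −78 °C; NaOH, 30% H2O2, 0 °C to rt
Reagents that add atoms: none
Why: Brown allylboration: allyl transfer from magnesium to boron gives 8, which adds through a chair Zimmerman–Traxler transition state in which the isopinocampheyl groups from (−)-α-pinene send allyl to the Re face of the aldehyde, setting 5R (4,5-anti) by reagent control against the weak Felkin preference for the syn isomer.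

Step 6
Reactants: 9 (4R,5S,9E)-11-[(tert-butyldimethylsilyl)oxy]-5,9-dimethylundeca-1,9-dien-4-yl alcohol + 10 2-(bromomethyl)acrylic acid
Product: 11 (4R,5S,9E)-11-[(tert-butyldimethylsilyl)oxy]-5,9-dimethylundeca-1,9-dien-4-yl 2-(bromomethyl)acrylate
Conditions: DCC, DMAP (0.1 equiv), CH2Cl2, 0 °C
Reagents that add atoms: none
Why: Steglich esterification acylates the C5 hydroxyl without breaking the C5–O bond, and the small DMAP charge at 0 °C should keep amine attack on the allylic bromide low.

Step 7
Reactants: 11 (4R,5S,9E)-11-[(tert-butyldimethylsilyl)oxy]-5,9-dimethylundeca-1,9-dien-4-yl 2-(bromomethyl)acrylate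
Product: 12 (6R)-3-(bromomethyl)-6-[(2S,6E)-8-[(tert-butyldimethylsilyl)oxy]-6-methyloct-6-en-2-yl]-5,6-dihydro-2H-pyran-2-one
Conditions: second-generation Hoveyda–Grubbs catalyst RuCl2(H2IMes)(=CH-C6H4-2-OiPr) (5 mol%), toluene (5 mM), 80 °C, argon sparge
Reagents that add atoms: none
Why: Ring-closing metathesis between the monosubstituted alkene, where the carbene loads, and the 1,1-disubstituted acrylate closes the six-membered enoate (O, C5, C6, C7, C11, C12) with loss of ethylene, as with methacrylates; the phosphine-free catalyst avoids alkylation of free phosphine by the allylic bromide, and the trisubstituted 9,10-alkene is too hindered to take part.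

Step 8
Reactants: 12 (6R)-3-(bromomethyl)-6-[(2S,6E)-8-[(tert-butyldimethylsilyl)oxy]-6-methyloct-6-en-2-yl]-5,6-dihydro-2H-pyran-2-one
Product: 13 (6R)-3-(bromomethyl)-6-[(2S,6E)-8-hydroxy-6-methyloct-6-en-2-yl]-5,6-dihydro-2H-pyran-2-one
Conditions: 48% aq. HF, MeCN, 0 °C
Reagents that add atoms: none
Why: Acidic fluoride cleavage of a primary allylic silyl ether; the amine-free medium is chosen because pyridine or basic fluoride sources would displace the allylic bromide, while lactone and alkenes are inert.

Step 9
Reactants: 13 (6R)-3-(bromomethyl)-6-[(2S,6E)-8-hydroxy-6-methyloct-6-en-2-yl]-5,6-dihydro-2H-pyran-2-one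
Product: 14 (6R)-3-(bromomethyl)-6-{(2S)-5-[(2S,3S)-3-(hydroxymethyl)-2-methyloxiran-2-yl]pentan-2-yl}-5,6-dihydro-2H-pyran-2-one
Conditions: Ti(OiPr)4, L-(+)-diethyl tartrate, t-BuOOH (in decane), 4 Å MS, CH2Cl2, −20 °C; aq. tartaric acid work-up
Reagents that add atoms: tert-butyl hydroperoxide, CC(C)(C)OO
Why: Sharpless asymmetric epoxidation of an E-trisubstituted primary allylic alcohol: the titanium L-tartrate complex delivers oxygen to the face that gives the (2S,3S)-epoxy alcohol, as with geraniol, which sets C9 and C10, and neither the electron-poor enoate nor the allylic bromide is a substrate.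

Step 10
Reactants: 14 (6R)-3-(bromomethyl)-6-{(2S)-5-[(2S,3S)-3-(hydroxymethyl)-2-methyloxiran-2-yl]pentan-2-yl}-5,6-dihydro-2H-pyran-2-one
Product: 15 (2R,3S)-3-{(4S)-4-[(2R)-5-(bromomethyl)-6-oxo-3,6-dihydro-2H-pyran-2-yl]pentyl}-3-methyloxirane-2-carbaldehyde
Conditions: Dess–Martin periodinane, NaHCO3, CH2Cl2, 0 °C to rt; used directly
Reagents that add atoms: none
Why: Buffered Dess–Martin oxidation converts the primary epoxy alcohol into the epoxy aldehyde without opening the oxirane; C9 is an oxirane carbon and does not epimerise (its descriptor changes by priority only).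

Step 11
Reactants: 15 (2R,3S)-3-{(4S)-4-[(2R)-5-(bromomethyl)-6-oxo-3,6-dihydro-2H-pyran-2-yl]pentyl}-3-methyloxirane-2-carbaldehyde
Product: 18 (4S,5R,7R,8R,9S,10S)-9,10-epoxy-5-hydroxygermacr-11(13)-en-12,8-olide, via allylchromium dichloride 16 (not isolated), via bridged hydroxy δ-lactone 17 (not isolated)
Conditions: CrCl2 (10 equiv), THF, rt, 15 added by syringe pump (final 2 mM); then sat. aq. NH4Cl
Reagents that add atoms: none
Why: Two equivalents of CrCl2 (divalent chromium) reduce the allylic C–Br bond to the allylchromium species 16 (trivalent chromium), in which the pyranone holds C6 trans to the metal-bearing C13 across C11=C7; this adds through its γ-carbon C7 to the formyl carbon C8 in a closed chair transition state with shift of the double bond, which is the Nozaki–Hiyama–Kishi allylation in its intramolecular Barbier form, the closest known cases being closures of formyl-tethered 2-(bromomethyl)enoates to ten-membered germacranolides and additions of 3-(bromomethyl) unsaturated lactones to aldehydes followed by lactone exchange. The carbocycle C1–C10 closes by this C7–C8 bond (10-exo-trig addition to the carbonyl group), leaving C11=C13 as the exocyclic methylene in bridged lactone 17 (held as its chromium alkoxide); the γ-lactone then closes by 5-exo-trig attack of the C8 oxygen on C12, and the tetrahedral intermediate expels O5, so the six-membered lactone opens and the C5 hydroxyl is released, driven by loss of the bridged bicycle and the preference for the five-membered lactone. C7 is controlled by C5, because the seven-atom chain C4–C3–C2–C1–C10–C9–C8 can bridge the 1,3-positions of the six-membered lactone on one face only, so C8 must bond to the face of C7 cis to the C5 side chain. C8 is controlled by C7 through the ring-locked E-type allyl geometry, which in the chair transition state gives the anti relation of O8 and C6 and hence the trans lactone, with chromium chelation between the formyl and epoxide oxygens favouring the same aldehyde face. The step needs ring closure to beat intermolecular allylation, which slow addition at about 2 mM and the stiffening by the trans-epoxide and the pyranone should secure, and it needs γ-attack with anti topology, which is inherent to allylchromium reagents; epoxide and enoate are inert to CrCl2 at room temperature. Any 17 that survives work-up would be carried on, since the acid of step 12 also promotes the acyl shift.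

Step 12
Reactants: 18 (4S,5R,7R,8R,9S,10S)-9,10-epoxy-5-hydroxygermacr-11(13)-en-12,8-olide
Product: 19 (4S,5R,7R,8R,9S,10R)-5,10-epoxy-9-hydroxygermacr-11(13)-en-12,8-olide
Conditions: CSA (0.2 equiv), CH2Cl2, 0 °C
Reagents that add atoms: none
Why: Acid-catalysed transannular etherification by epoxide opening: protonation weakens the bond to tertiary C10, O5 attacks C10 from inside the ring anti to the epoxide oxygen, so C10 is inverted while C9 keeps its oxygen and configuration, both oxepanes closing at once (7-exo through C4–C1, 7-endo through C6–C9), and attack at secondary C9 is disfavoured by the adjacent acyloxy-bearing C8.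

Step 13
Reactants: 20 tiglic acid
Product: 21 (R)-2-methylbutanoic acid
Conditions: Ru(OAc)2[(R)-H8-BINAP] (0.5 mol%), H2 (2 atm), MeOH, rt
Reagents that add atoms: none
Why: Carboxylate-directed Noyori-type asymmetric hydrogenation of an α,β-unsaturated acid, for which tiglic acid is the standard substrate; the R ligand should give the R acid, and the sense would be checked by optical rotation before use.

Step 14
Reactants: 19 (4S,5R,7R,8R,9S,10R)-5,10-epoxy-9-hydroxygermacr-11(13)-en-12,8-olide + 21 (R)-2-methylbutanoic acid
Product: 23 (4S,5R,7R,8R,9S,10R)-5,10-epoxy-9-[(2R)-2-methylbutanoyloxy]germacr-11(13)-en-12,8-olide (CNP0136059.1), via mixed anhydride 22 (not isolated)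
Conditions: 21, 2,4,6-trichlorobenzoyl chloride, Et3N, THF, 0 °C to rt; then 19, DMAP, toluene, rt
Reagents that add atoms: none
Why: Yamaguchi esterification: mixed anhydride 22 passes the aliphatic acyl group through the acylpyridinium to the hindered C9 hydroxyl with retention at C9 (its C–O bond is not broken), and the absence of an acid chloride and of strong base should preserve the α-centre of the acid and the α-methylene lactone.

Compound list
1 | geraniol, (2E)-3,7-dimethylocta-2,6-dien-1-ol | CC(C)=CCC/C(C)=C/CO | starting material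
2 | geranyl tert-butyldimethylsilyl ether | CC(C)=CCC/C(C)=C/CO[Si](C)(C)C(C)(C)C | intermediate
3 | (2E,6E)-8-[(tert-butyldimethylsilyl)oxy]-2,6-dimethylocta-2,6-dienal (not isolated) | O=C/C(C)=C/CC/C(C)=C/CO[Si](C)(C)C(C)(C)C | intermediate
4 | (2E,6E)-8-[(tert-butyldimethylsilyl)oxy]-2,6-dimethylocta-2,6-dien-1-ol | OC/C(C)=C/CC/C(C)=C/CO[Si](C)(C)C(C)(C)C | intermediate
5 | (2S,6E)-8-[(tert-butyldimethylsilyl)oxy]-2,6-dimethyloct-6-en-1-ol | OC[C@@H](C)CCC/C(C)=C/CO[Si](C)(C)C(C)(C)C | intermediate
6 | (2S,6E)-8-[(tert-butyldimethylsilyl)oxy]-2,6-dimethyloct-6-enal | O=C[C@@H](C)CCC/C(C)=C/CO[Si](C)(C)C(C)(C)C | intermediate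
7 | allylmagnesium bromide | C=CC[Mg]Br | starting material
8 | B-allyldiisopinocampheylborane derived from (−)-α-pinene (not isolated) | C=CCB([C@H]1C[C@H]2C[C@@H]([C@@H]1C)C2(C)C)[C@H]1C[C@H]2C[C@@H]([C@@H]1C)C2(C)C | intermediate
9 | (4R,5S,9E)-11-[(tert-butyldimethylsilyl)oxy]-5,9-dimethylundeca-1,9-dien-4-ol | C=CC[C@@H](O)[C@@H](C)CCC/C(C)=C/CO[Si](C)(C)C(C)(C)C | intermediate
10 | 2-(bromomethyl)acrylic acid | C=C(CBr)C(=O)O | starting material
11 | (4R,5S,9E)-11-[(tert-butyldimethylsilyl)oxy]-5,9-dimethylundeca-1,9-dien-4-yl 2-(bromomethyl)acrylate | C=C(CBr)C(=O)O[C@H](CC=C)[C@@H](C)CCC/C(C)=C/CO[Si](C)(C)C(C)(C)C | intermediate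
12 | (6R)-3-(bromomethyl)-6-[(2S,6E)-8-[(tert-butyldimethylsilyl)oxy]-6-methyloct-6-en-2-yl]-5,6-dihydro-2H-pyran-2-one | O=C1O[C@H](CC=C1CBr)[C@@H](C)CCC/C(C)=C/CO[Si](C)(C)C(C)(C)C | intermediate
13 | (6R)-3-(bromomethyl)-6-[(2S,6E)-8-hydroxy-6-methyloct-6-en-2-yl]-5,6-dihydro-2H-pyran-2-one | O=C1O[C@H](CC=C1CBr)[C@@H](C)CCC/C(C)=C/CO | intermediate
14 | (6R)-3-(bromomethyl)-6-{(2S)-5-[(2S,3S)-3-(hydroxymethyl)-2-methyloxiran-2-yl]pentan-2-yl}-5,6-dihydro-2H-pyran-2-one | O=C1O[C@H](CC=C1CBr)[C@@H](C)CCC[C@]2(C)O[C@H]2CO | intermediate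
15 | (2R,3S)-3-{(4S)-4-[(2R)-5-(bromomethyl)-6-oxo-3,6-dihydro-2H-pyran-2-yl]pentyl}-3-methyloxirane-2-carbaldehyde | O=C1O[C@H](CC=C1CBr)[C@@H](C)CCC[C@]2(C)O[C@H]2C=O | intermediate
16 | allylchromium dichloride from 15 (CH2Br replaced by CH2CrCl2; not isolated) | O=C1O[C@H](CC=C1C[Cr](Cl)Cl)[C@@H](C)CCC[C@]2(C)O[C@H]2C=O | intermediate
17 | (4S,5R,7R,8R,9S,10S)-9,10-epoxy-8-hydroxygermacr-11(13)-en-12,5-olide, δ-lactone bridging C5 and C7 of the ten-membered ring (chromium alkoxide in the flask; not isolated) | C=C1C(=O)O[C@@H]2C[C@H]1[C@@H](O)[C@@H]1O[C@@]1(C)CCC[C@@H]2C | intermediate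
18 | (4S,5R,7R,8R,9S,10S)-9,10-epoxy-5-hydroxygermacr-11(13)-en-12,8-olide (trans-fused α-methylene-γ-lactone, trans-epoxide, free C5 hydroxyl) | C=C1C(=O)O[C@@H]2[C@@H]1C[C@@H](O)[C@@H](C)CCC[C@]3(C)O[C@@H]23 | intermediate
19 | (4S,5R,7R,8R,9S,10R)-5,10-epoxy-9-hydroxygermacr-11(13)-en-12,8-olide (ether-bridged core, free C9 hydroxyl) | C=C1C(=O)O[C@@H]2[C@@H]1C[C@H]1O[C@](C)(CCC[C@@H]1C)[C@H]2O | intermediate
20 | tiglic acid, (E)-2-methylbut-2-enoic acid | C/C=C(\C)C(=O)O | starting material
21 | (R)-2-methylbutanoic acid | CC[C@@H](C)C(=O)O | intermediate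
22 | (2R)-2-methylbutanoic 2,4,6-trichlorobenzoic anhydride (not isolated) | CC[C@@H](C)C(=O)OC(=O)c1c(Cl)cc(Cl)cc1Cl | intermediate
23 | CNP0136059.1, (4S,5R,7R,8R,9S,10R)-5,10-epoxy-9-[(2R)-2-methylbutanoyloxy]germacr-11(13)-en-12,8-olide | C=C1C(=O)O[C@@H]2[C@@H]1C[C@H]1O[C@](C)(CCC[C@@H]1C)[C@H]2OC(=O)[C@H](C)CC | target

Total step count: 14. Longest linear sequence: 13 steps (steps 1–12 and 14, geraniol to target); step 13 is a one-step side branch.

Steps most likely to fail

Step 11. Oligomerisation may outrun ring closure, a boat-like transition state may give the C8 epimer, or the chromium Lewis acids may erode the epoxy aldehyde. The fallback postpones the epoxide. Setting out from allylic alcohol 13, MnO2 in CH2Cl2 would give the (E)-enal F1. CrCl2 in THF at high dilution would then close the ring through the allylchromium species F2 and the bridged allylic-alcohol lactone F3 to the 9,10-(E)-olefinic 5-hydroxy trans-lactone F4. This enal closure is the best-established route to germacranolides, because the E-alkene stiffens the chain and the enal is a sturdier electrophile. Epoxidation of the 9,10-alkene of F4 would follow, by Shi epoxidation with the enantiomer of the D-fructose-derived ketone, chosen for the 9S,10S epoxide (KHSO5 as 2KHSO5·KHSO4·K2SO4, K2CO3, MeCN/dimethoxymethane/water, 0 °C). The electron-poor methylene lactone should not be attacked, and the sequence comes back to the route at 18.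

Step 12. The hydroxyl may fail to reach the rear of C10 in the reactive conformer, so that proton loss to allylic alcohols or a hydride shift from C9 takes over, or it may attack C9 to give a tetrahydropyran. The fallback makes the C10–O bond by addition to an alkene instead of substitution. Setting out from 18, Al(OiPr)3 in hot toluene would isomerise the epoxide to the 10(14)-exocyclic allylic alcohol F5, with C9 untouched. Iodoetherification (N-iodosuccinimide, MeCN, 0 °C) would deliver O5 to the tertiary end of the iodonium ion and give the 14-iodo 5,10-ether F6. The configuration at C10 is dictated by C5, because a one-atom oxygen bridge can span the ring on one side only. Radical deiodination (Bu3SnH, Et3B/air, toluene, 0 °C) would come back to the route at 19.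

Step 7. The catalyst may be lost through reaction with the allylic bromide, or closure onto the hindered, electron-poor 1,1-disubstituted alkene may be slow enough for dimerisation through the terminal alkene to take over. The fallback closes the ring before the bromomethyl group is present. Setting out from 9, acryloyl chloride and iPr2NEt (CH2Cl2, 0 °C) would give the acrylate F7. Ring-closing metathesis with the second-generation Grubbs catalyst RuCl2(H2IMes)(PCy3)(=CHPh) in refluxing CH2Cl2 would give the unsubstituted dihydropyranone F8. A Morita–Baylis–Hillman reaction with aqueous formaldehyde (imidazole, THF/water) would give the 3-(hydroxymethyl)pyranone F9. Appel bromination (CBr4, PPh3, CH2Cl2, 0 °C) would come back to the route at 12.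

Further compounds
F1 | step 11 | (2E,7S)-7-[(2R)-5-(bromomethyl)-6-oxo-3,6-dihydro-2H-pyran-2-yl]-3-methyloct-2-enal | O=C1O[C@H](CC=C1CBr)[C@@H](C)CCC/C(C)=C/C=O
F2 | step 11 | allylchromium dichloride from F1 (CH2Br replaced by CH2CrCl2) | O=C1O[C@H](CC=C1C[Cr](Cl)Cl)[C@@H](C)CCC/C(C)=C/C=O
F3 | step 11 | (9E)-8-hydroxygermacra-9,11(13)-dien-12,5-olide, δ-lactone bridging C5 and C7 | C=C1C(=O)O[C@@H]2C[C@H]1[C@@H](O)/C=C(C)/CCC[C@@H]2C
F4 | step 11 | (9E)-5-hydroxygermacra-9,11(13)-dien-12,8-olide, trans-fused lactone | C=C1C(=O)O[C@@H]2[C@@H]1C[C@@H](O)[C@@H](C)CCC/C(C)=C/2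
F5 | step 12 | 5,9-dihydroxygermacra-10(14),11(13)-dien-12,8-olide, configuration at C4, C5, C7, C8 and C9 as in 18 | C=C1C(=O)O[C@@H]2[C@@H]1C[C@@H](O)[C@@H](C)CCCC(=C)[C@H]2O
F6 | step 12 | 5,10-epoxy-9-hydroxy-14-iodogermacr-11(13)-en-12,8-olide, configuration as in 19 | C=C1C(=O)O[C@@H]2[C@@H]1C[C@H]1O[C@](CI)(CCC[C@@H]1C)[C@H]2O
F7 | step 7 | (4R,5S,9E)-11-[(tert-butyldimethylsilyl)oxy]-5,9-dimethylundeca-1,9-dien-4-yl acrylate | C=CC(=O)O[C@H](CC=C)[C@@H](C)CCC/C(C)=C/CO[Si](C)(C)C(C)(C)C
F8 | step 7 | (6R)-6-[(2S,6E)-8-[(tert-butyldimethylsilyl)oxy]-6-methyloct-6-en-2-yl]-5,6-dihydro-2H-pyran-2-one | O=C1O[C@H](CC=C1)[C@@H](C)CCC/C(C)=C/CO[Si](C)(C)C(C)(C)C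
F9 | step 7 | (6R)-3-(hydroxymethyl)-6-[(2S,6E)-8-[(tert-butyldimethylsilyl)oxy]-6-methyloct-6-en-2-yl]-5,6-dihydro-2H-pyran-2-one | O=C1O[C@H](CC=C1CO)[C@@H](C)CCC/C(C)=C/CO[Si](C)(C)C(C)(C)C
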